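Ring locants used throughout: C1 (lactone O–CH), C2 (ring-fusion CH), C3 (CHOH), C4 (C=O), C5 (CHMe), C6–C8 (CH2), C9 (C(OH)Me), C10 (CH–O-isovaleryl); lactone carbons C11 (α-carbon), C12 (C=O), C13 (exocyclic CH2).

## Analysis of the target

The target 26 is a cyclodecane that is trans-fused at C1–C2 to an α-methylene-γ-butyrolactone. It has six stereocentres, (1R,2S,3S,5S,9R,10S) in these locants. C1–O and C3–OH lie on one face of the ring and the C2–C11 bond on the other; C9–OH and C10–O are cis to each other and opposite to C1–O; the C5 methyl is trans to C3–OH across the ketone. The sensitive groups are the α-methylene lactone (a Michael acceptor that tolerates neither enolates nor hydrides), the C3/C4 α-ketol, the epimerisable C5 centre, and the tertiary C9 alcohol next to an ester. In addition, O3 is γ to C12 just as O1 is, so base can move the lactone from O1 to O3. The difficulty is threefold: a ten-membered ring is penalised on closure, the stereocentres sit on a flexible ring without a rigid template, and the two halves of the ring have the same carbon pattern but different oxidation states. The structural feature used is that C4 and C10 are 1,5-related through C3–C2–C1, each has a methyl-bearing neighbour on its far side (C5, C9), and these are linked by three methylenes (C6–C8). Without the extra oxygens the carbocycle is a mirror-symmetric dimethylcyclodecane-1,5-dione with the mirror plane through C2 and C7. If the C5–C10 bond is drawn in, C1–C5 and C10 are the ring of a 5-substituted 2-methylcyclohexane-1,3-dione, and C6–C9 with the C9 methyl are a 1-methylcyclobutene.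

## Retrosynthetic reasoning

**26 back to 23 (C13).** The last step only removes the C3 silyl ether of 25 under acidic fluoride conditions, so the finished molecule never sees base. The C11=C13 double bond is cut next: it comes from elimination in the hydroxymethyl lactone 23, so the Michael acceptor exists for two steps only. C13 itself is traced back to formaldehyde 11, added to the ester enolate of the bis(enol ether) 10. That is the one stage at which the ester α-position is the most acidic site; a methylenation of the finished lactone would have to compete with the C4 ketone and the isovalerate.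

**23 back to 21 (lactone C12–O1).** The lactone is opened to the ester 21. Because O1 and O3 can both reach C12, the ring is closed when O3 is silylated and O1 alone is freed; its triethylsilyl ether is the most labile silyl group present. Closing the lactone late also keeps an acyloxy group off C1 while C10 is a ketone, where it would make C1–H the most acidic proton.

**21 back to 17 and 18 (C3–O, isovalerate).** The C3–O bond is cut to the silyl enol ether of 19; a Rubottom oxidation delivers C3–O already silylated. This enol ether has masked C4 since 10, protecting it from hydride, from enolisation toward C5 and from transannular aldol addition with C10. The ester is cut to the diol 17 and isovaleric anhydride 18, at the point where C10–OH is the only secondary hydroxyl.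

**17 back to 15 (C10–H, C9–O).** Both come from the C10 ketone of 15. The C9 hydroxyl is put in by enolate hydroxylation; the silyloxy group on C1 sends deprotonation to C9. The new hydroxyl then steers a chelation-controlled reduction at C10. In this order C9 controls C10 and only one ketone is ever free.

**15 back to 13 (C1–O, the two halves).** 13 carries two constitutionally equivalent silyl enol ethers on either side of C2. A ligand-controlled osmylation oxidises one of them. The forward step must choose the arm and the face; in doing so it sets C1, fixes C2 and leaves the other arm as the C4 mask. This is where the symmetric plan pays its price.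

**13 back to 9.** Both carbonyls of the dione 9 are converted to kinetic enol ethers (CH2 over CHMe) to give 10. With no free ketone, the transannular aldol addition that threatens a cyclodecane-1,5-dione is impossible and the ester can be deprotonated.

**9 back to 8 (C6–C9).** Re-forming the C6–C9 bond gives the cyclobutane-fused cyclooctanedione 8. In the forward direction a ketyl at C10 cleaves this ring-fusion bond, so the ten-membered ring arises by ring expansion and not by end-to-end closure.

**8 back to 4 and 6 (key disconnection).** Cutting C9–C10 and C5–C6 and reconnecting C5–C10 gives the dione enol 4 and 1-methylcyclobutene 6. These two bonds join each methyl-bearing carbon to its neighbour, so all ten ring carbons, both methyls and the C2 side chain come from two simple pieces in one photochemical step. The forward reaction must add the alkene head-to-tail and then fragment.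

**4 back to 1 and 3; 6 back to 5.** 4 is the C-methylation product of the dione 2 with iodomethane 3, and 2 is the partial hydrogenation product of the resorcinol 1. 6 is the endocyclic isomer of methylenecyclobutane 5.

## Alternatives that were turned down

**Alternative 1:** The ring is cut at C7–C8. In the forward step a sulfone-stabilised carbanion at C7 opens a terminal epoxide at its CH2 end (C8), closing the ring and releasing the C9 tertiary alkoxide to give the ten-membered sulfone A1. In its favour, C9 comes from an enantiopure epoxide and every other centre is set in an open chain under reagent control. On stereochemical predictability this plan is stronger than the chosen one, which relies on facial selectivity in a flexible ring. Against it: the closure is an intermolecular-type alkylation forced into a ten-membered transition state and needs high dilution, and A1 shows the cost in protecting groups (ketal, PMB, two TBS, TES). After the key step the sulfone must be removed reductively and the C2 side chain oxidised and lactonised, so the linear sequence is long. The chosen strategy offers instead the whole carbocycle in four steps and ring formation driven by strain release.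

**Alternative 2:** The ring is cut at C1–C10. A single-electron reductant couples two aldehydes to the C1/C10 diol, and the C1 alkoxide closes the lactone on a pendant ester in the same flask, giving hydroxy lactone A2. In its favour, ring, diol and lactone form together, and the lactonisation tells O1 from O10 without a protecting group. Against it: two new stereocentres are created in the ring-closing event with no reliable control relative to C2 and C9, and the C10 aldehyde sits next to a fully substituted carbon. A2 still lacks the methylene group, the isovalerate and the free ketone, and the dithiane must come off a molecule that by then holds an α-methylene lactone. Its stereochemical risk is of the same kind as in the chosen route but is concentrated in the macrocyclisation; the chosen route spreads it over steps that can each be corrected.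

**Alternative 3:** The ring is cut at C2–C3. A divalent chromium salt turns a 3-(bromomethyl)butenolide into an allylchromium species that adds through C2 to a tethered C3 aldehyde, closing the ring with the α-methylene lactone complete and giving dithioketal A3, one deprotection from the target. This is the strongest alternative. The end-game is shorter than the chosen one, the methylene lactone never has to be made on a loaded ring, and the chair-like allylation sets C2 and C3 together. Against it: the entire C3–C10 chain with C5, C9, C10 and the butenolide centre C1 must be built linearly first, the aldehyde is neopentyl-like next to the dithiane, the closure needs high dilution and a large excess of the chromium salt, and the final dithiane removal needs oxidising or alkylating conditions in the presence of the methylene lactone and the α-ketol. The chosen strategy is weaker in its end-game but reaches the ring skeleton much faster and uses no macrocyclisation.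

Key step: step 4

Assumption: centres that form without control and are reset or erased later (C5 and C9 from 8 on, C9 until step 9, C5 until step 14, C11 in 12–24) are carried as mixtures of epimers, and their SMILES leave those centres open; 8 is racemic.

Step 1
Reactants: 1 methyl 3,5-dihydroxyphenylacetate
Product: 2 methyl 2-(3,5-dioxocyclohexyl)acetate
Conditions: H2 (4 atm), 5% Rh/Al2O3, NaOH (1.0 equiv), H2O–MeOH, 25 °C; then HCl (aq) to pH 3
Reagents that add atoms: none
Why: Partial hydrogenation of a resorcinol monoanion stops at the cyclohexane-1,3-dione because the product is held as its enolate salt, which is not reduced further (dihydroresorcinol synthesis); the methyl ester survives the weakly basic medium.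

Step 2
Reactants: 2 methyl 2-(3,5-dioxocyclohexyl)acetate; 3 iodomethane
Product: 4 methyl 2-(3-hydroxy-4-methyl-5-oxocyclohex-3-en-1-yl)acetate
Conditions: NaOH (1.0 equiv), H2O–MeOH, 60 °C, sealed vessel
Reagents that add atoms: none
Why: C-Alkylation of a 1,3-dione enolate in protic medium, where hydrogen bonding to the enolate oxygens suppresses O-methylation (classical 2-methylcyclohexane-1,3-dione synthesis); the enolate solution is near neutral, so the ester is not hydrolysed.

Step 3
Reactants: 5 methylenecyclobutane
Product: 6 1-methylcyclobutene
Conditions: KOt-Bu (0.2 equiv), DMSO, 70 °C; fractional distillation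
Reagents that add atoms: none
Why: Base-mediated allylic prototropic isomerisation to the more substituted endocyclic alkene, which should be favoured at equilibrium and is taken off by distillation.

Step 4
Reactants: 4 methyl 2-(3-hydroxy-4-methyl-5-oxocyclohex-3-en-1-yl)acetate; 6 1-methylcyclobutene
Product: 8 methyl 2-(cis-1,7-dimethyl-2,6-dioxobicyclo[6.2.0]decan-4-yl)acetate (racemic), via cyclobutanol photoadduct 7 (not isolated)
Conditions: hν (medium-pressure Hg lamp, Pyrex, λ > 290 nm), 6 (8 equiv), MeCN, −20 °C, degassed, partial conversion
Reagents that add atoms: none
Why: De Mayo reaction: enol 4 is a hydrogen-bonded β-hydroxy enone whose triplet adds to 6 through a 1,4-biradical to give cyclobutanol 7. 7 is a β-hydroxy ketone locked in a bicyclo[2.2.0]hexane, so retro-aldol cleavage of the old enol bond C5–C10 should follow spontaneously and expand the six-membered ring by the two alkene carbons to the eight-membered 1,5-dione 8, with the bonds C9–C10 and C5–C6 in place. The closest known reaction type is the photoaddition of cyclohexane-1,3-dione enols to cycloalkenes with retro-aldol ring expansion; only the alkene partner is new. The four-membered ring closes by recombination of the biradical after the first bond has formed; the eight-membered ring is not closed end to end but arises by ring expansion. The C6/C9 ring fusion is cis because both bonds are made to the same face of the cyclobutene, the only way to fuse a second four-membered ring; C5 is set by ketonisation without control; both are racemic and are erased later, and C2 is a spectator. The step needs the head-to-tail orientation (methyl-bearing alkene carbon to the oxygen-bearing enol carbon C10), which is the usual orientation of electron-rich alkenes with triplet enones and also avoids joining the two methyl-bearing carbons. It also needs the enol and not the product to absorb, which the Pyrex filter, the excess of 6 and stopping short of full conversion should secure.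

Step 5
Reactants: 8 methyl 2-(cis-1,7-dimethyl-2,6-dioxobicyclo[6.2.0]decan-4-yl)acetate
Product: 9 methyl 2-(5,9-dimethyl-4,10-dioxocyclodec-2-yl)acetate (target ring locants; mixture of C5/C9 epimers)
Conditions: SmI2 (2.5 equiv), HMPA (12 equiv), t-BuOH (2.2 equiv), THF, −20 → 0 °C
Reagents that add atoms: none
Why: Ketyl fragmentation of a cyclobutyl ketone with samarium diiodide: the C10 ketyl cleaves the ring-fusion bond C9–C6, which releases the cyclobutane strain and gives the secondary radical, and the trivalent samarium enolate and the reduced C6 centre are protonated by t-BuOH. HMPA-saturated samarium should disfavour the chelated transannular pinacol coupling with C4, and the proton source intercepts the enolate before it can add to C4.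

Step 6
Reactants: 9 methyl 2-(5,9-dimethyl-4,10-dioxocyclodec-2-yl)acetate
Product: 10 methyl 2-[4,10-bis(tert-butyldimethylsilyloxy)-5,9-dimethylcyclodeca-3,10(1)-dien-2-yl]acetate (enol ethers C3=C4 and C10=C1, ring-cis)
Conditions: LiN(i-Pr)2 (2.3 equiv), THF, −78 °C (9 added to the base); TBSCl (2.6 equiv), HMPA, −78 → 0 °C
Reagents that add atoms: tert-butyldimethylsilyl chloride, CC(C)(C)[Si](C)(C)Cl
Why: Kinetic deprotonation removes the methylene protons at C1 and C3 in preference to the methine protons at C5 and C9, and O-silylation traps both enolates. The C1 and C3 enolates cannot add across the ring (a four-membered ring would result), and once both carbonyls are masked the aldol addition of C9 to C4 is excluded for good.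

Step 7
Reactants: 10 methyl 2-[4,10-bis(tert-butyldimethylsilyloxy)-5,9-dimethylcyclodeca-3,10(1)-dien-2-yl]acetate; 11 formaldehyde (gas, from paraformaldehyde)
Product: 13 methyl 3-(tert-butyldimethylsilyloxy)-2-[4,10-bis(tert-butyldimethylsilyloxy)-5,9-dimethylcyclodeca-3,10(1)-dien-2-yl]propanoate, via hydroxymethyl ester 12 (not isolated)
Conditions: LiN(i-Pr)2 (1.2 equiv), THF, −78 °C; 11; then TBSOTf (1.5 equiv), −78 → −40 °C
Reagents that add atoms: tert-butyldimethylsilyl triflate, CC(C)(C)[Si](C)(C)OS(=O)(=O)C(F)(F)F
Why: With the ketones masked the ester α-protons are the only acidic ones; the lithium enolate adds to monomeric formaldehyde (aldol hydroxymethylation) and the aldolate is silylated in the flask. The new carbon is the future C13; the C11 centre is uncontrolled and is erased in step 14.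

Step 8
Reactants: 13 methyl 3-(tert-butyldimethylsilyloxy)-2-[4,10-bis(tert-butyldimethylsilyloxy)-5,9-dimethylcyclodeca-3,10(1)-dien-2-yl]propanoate
Product: 15 C1-triethylsilyloxy C10-ketone with the C3=C4 silyl enol ether retained (1R and 2R), via hydroxy ketone 14 (not isolated)
Conditions: OsO4 (1.0 equiv), (DHQD)2PHAL (1.1 equiv), toluene, −78 °C; NaHSO3 (aq), THF, 0 °C; crude 14, TESOTf, 2,6-lutidine, CH2Cl2, −78 °C
Reagents that add atoms: osmium tetroxide, O=[Os](=O)(=O)=O; triethylsilyl triflate, CC[Si](CC)(CC)OS(=O)(=O)C(F)(F)F
Why: Ligand-controlled osmylation of a silyl enol ether (Sharpless asymmetric dihydroxylation, stoichiometric variant); with the enol ether hydrogen placed in the hindered quadrant of the face mnemonic, the DHQD ligand delivers oxygen to the face that makes C1 (R). Of the two enol ethers only one has this face as the one the ring itself prefers (oxygen trans to the C2 branch), so it should react much faster; one reagent therefore sets C1, fixes C2 and distinguishes the two halves, whatever the configuration at C5, C9 and C11. The silyl hemiketal collapses to the ketone, and neutral work-up with immediate silylation at −78 °C keeps the C1 hydroxyl from closing onto the ester.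

Step 9
Reactants: 15 C1-triethylsilyloxy C10-ketone with the C3=C4 silyl enol ether
Product: 16 C9 tertiary alcohol of 15 (9R)
Conditions: KN(SiMe3)2 (1.3 equiv), THF, −78 °C; 2-(phenylsulfonyl)-3-phenyloxaziridine; AcOH quench
Reagents that add atoms: 2-(phenylsulfonyl)-3-phenyloxaziridine, O=S(=O)(N1OC1c1ccccc1)c1ccccc1
Why: An α-silyloxy ketone is deprotonated on its non-oxygenated side, so only the C9 enolate forms (C4 is masked and the ester α-proton is far less acidic); Davis hydroxylation of this enolate should occur on the peripheral face, anti to the C1–C2 ring bond, which places the C9 hydroxyl trans to C1–O as required.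

Step 10
Reactants: 16 C9 tertiary alcohol of 15
Product: 17 C9,C10-diol (9R,10S)
Conditions: Zn(BH4)2, Et2O, −30 → 0 °C; then H2O
Reagents that add atoms: none
Why: Chelation-controlled reduction: zinc bridges the C9 hydroxyl and the C10 carbonyl (the silyl ether at C1 does not chelate) and hydride attacks the chelate from the side of the C9 methyl group, away from the ring chain, which gives the C9–OH/C10–OH cis diol; the ester, silyl ethers and enol ether are inert to Zn(BH4)2.

Step 11
Reactants: 17 C9,C10-diol; 18 isovaleric anhydride
Product: 19 C10 isovalerate of 17
Conditions: DMAP, Et3N, CH2Cl2, 25 °C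
Reagents that add atoms: none
Why: DMAP-catalysed acylation of the only secondary hydroxyl; the tertiary C9 hydroxyl does not react under these conditions and the silyl enol ether is untouched.

Step 12
Reactants: 19 C10 isovalerate of 17
Product: 21 C3-(tert-butyldimethylsilyloxy) C4-ketone (3S), via silyloxy epoxide 20 (not isolated)
Conditions: mCPBA, CH2Cl2, −20 → 0 °C
Reagents that add atoms: 3-chloroperbenzoic acid, OOC(=O)c1cccc(Cl)c1
Why: Rubottom oxidation: the peracid epoxidises the electron-rich enol ether and the silyloxy epoxide opens with 1,4-silyl migration, so C3–O emerges already protected; oxygen should arrive trans to the C2 branch, the same 1,2-induction that operated at C1 on the mirror-related arm.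

Step 13
Reactants: 21 C3-(tert-butyldimethylsilyloxy) C4-ketone
Product: 23 trans-fused γ-lactone bearing CH2OH at C11 with C3–OTBS retained, via hydroxy ester 22 (not isolated)
Conditions: CSA (0.2 equiv), MeOH, 0 °C; then CSA (cat.), toluene, 40 °C
Reagents that add atoms: none
Why: Acidic methanolysis removes the triethylsilyl ether and the primary silyl ether but not the hindered secondary one at C3; the freed C1 hydroxyl is then the only hydroxyl that can form a five-membered ring with the ester, so acid-catalysed lactonisation gives the lactone on the correct oxygen.

Step 14
Reactants: 23 trans-fused γ-lactone bearing CH2OH at C11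
Product: 25 C3-O-TBS ether of the target (5S), via mesylate 24 (not isolated)
Conditions: MsCl (1.1 equiv), Et3N, CH2Cl2, −40 °C; then DBU, 0 → 25 °C
Reagents that add atoms: none
Why: The primary hydroxyl is mesylated selectively (C9–OH is tertiary, C3–O is protected) and the β-mesyloxy lactone undergoes E1cB elimination to the α-methylene lactone, which erases C11. Continued exposure to DBU should equilibrate C5 toward the epimer with the methyl group trans to the C3 silyloxy group; the minor epimer is separated and resubmitted.

Step 15
Reactants: 25 C3-O-TBS ether of the target
Product: 26 target, CNP0240128.1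
Conditions: HF·pyridine, pyridine, THF, 0 → 25 °C
Reagents that add atoms: none
Why: Fluoride cleavage of the secondary silyl ether under buffered acidic conditions, which avoid the basic conditions that would endanger the methylene lactone, the α-ketol and the position of the lactone.

Compound list

1 | methyl 3,5-dihydroxyphenylacetate | COC(=O)Cc1cc(O)cc(O)c1 | starting material
2 | methyl 2-(3,5-dioxocyclohexyl)acetate (enolised in solution) | COC(=O)CC1CC(=O)CC(=O)C1 | intermediate
3 | iodomethane | CI | starting material
4 | methyl 2-(3-hydroxy-4-methyl-5-oxocyclohex-3-en-1-yl)acetate (enol of the 2-methyl-1,3-dione; the two enol forms are enantiomers and interconvert) | COC(=O)CC1CC(O)=C(C)C(=O)C1 | intermediate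
5 | methylenecyclobutane | C=C1CCC1 | starting material
6 | 1-methylcyclobutene | CC1=CCC1 | intermediate
7 | cyclobutanol photoadduct: cyclohexanone cis-fused through C5–C10 to a bicyclo[2.2.0]hexane, tertiary hydroxyl on C10, methyls on C5 and C9 (racemic, one anti isomer drawn) | COC(=O)CC1CC(=O)[C@]2(C)[C@H]3CC[C@@]3(C)[C@]2(O)C1 | intermediate
8 | methyl 2-(cis-1,7-dimethyl-2,6-dioxobicyclo[6.2.0]decan-4-yl)acetate (racemic, ring fusion drawn as one enantiomer) | COC(=O)CC1CC(=O)C(C)[C@@H]2CC[C@]2(C)C(=O)C1 | intermediate
9 | methyl 2-(5,9-dimethyl-4,10-dioxocyclodec-2-yl)acetate | COC(=O)CC1CC(=O)C(C)CCCC(C)C(=O)C1 | intermediate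
10 | methyl 2-[4,10-bis(tert-butyldimethylsilyloxy)-5,9-dimethylcyclodeca-3,10(1)-dien-2-yl]acetate | COC(=O)CC1/C=C(O[Si](C)(C)C(C)(C)C)\C(C)CCCC(C)/C(O[Si](C)(C)C(C)(C)C)=C\1 | intermediate
11 | formaldehyde | C=O | starting material
12 | hydroxymethyl ester: 10 with CH2OH on C11 | COC(=O)C(CO)C1/C=C(O[Si](C)(C)C(C)(C)C)\C(C)CCCC(C)/C(O[Si](C)(C)C(C)(C)C)=C\1 | intermediate
13 | methyl 3-(tert-butyldimethylsilyloxy)-2-[4,10-bis(tert-butyldimethylsilyloxy)-5,9-dimethylcyclodeca-3,10(1)-dien-2-yl]propanoate | COC(=O)C(CO[Si](C)(C)C(C)(C)C)C1/C=C(O[Si](C)(C)C(C)(C)C)\C(C)CCCC(C)/C(O[Si](C)(C)C(C)(C)C)=C\1 | intermediate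
14 | hydroxy ketone: C1–OH (R), C10 ketone, C3=C4 silyl enol ether, C2 as in the target | COC(=O)C(CO[Si](C)(C)C(C)(C)C)[C@H]1/C=C(O[Si](C)(C)C(C)(C)C)\C(C)CCCC(C)C(=O)[C@@H]1O | intermediate
15 | C1 triethylsilyl ether of 14 | COC(=O)C(CO[Si](C)(C)C(C)(C)C)[C@H]1/C=C(O[Si](C)(C)C(C)(C)C)\C(C)CCCC(C)C(=O)[C@@H]1O[Si](CC)(CC)CC | intermediate
16 | 15 with tertiary hydroxyl at C9 (R) | COC(=O)C(CO[Si](C)(C)C(C)(C)C)[C@H]1/C=C(O[Si](C)(C)C(C)(C)C)\C(C)CCC[C@@](C)(O)C(=O)[C@@H]1O[Si](CC)(CC)CC | intermediate
17 | C9,C10-diol (9R,10S) | COC(=O)C(CO[Si](C)(C)C(C)(C)C)[C@H]1/C=C(O[Si](C)(C)C(C)(C)C)\C(C)CCC[C@@](C)(O)[C@@H](O)[C@@H]1O[Si](CC)(CC)CC | intermediate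
18 | isovaleric anhydride (3-methylbutanoic anhydride) | CC(C)CC(=O)OC(=O)CC(C)C | starting material
19 | C10 isovalerate of 17 | COC(=O)C(CO[Si](C)(C)C(C)(C)C)[C@H]1/C=C(O[Si](C)(C)C(C)(C)C)\C(C)CCC[C@@](C)(O)[C@@H](OC(=O)CC(C)C)[C@@H]1O[Si](CC)(CC)CC | intermediate
20 | C3,C4-silyloxy epoxide of 19 (oxygen trans to the C2 branch) | COC(=O)C(CO[Si](C)(C)C(C)(C)C)[C@H]1[C@@H]2O[C@]2(O[Si](C)(C)C(C)(C)C)C(C)CCC[C@@](C)(O)[C@@H](OC(=O)CC(C)C)[C@@H]1O[Si](CC)(CC)CC | intermediate
21 | C3-(tert-butyldimethylsilyloxy) C4-ketone (3S) | COC(=O)C(CO[Si](C)(C)C(C)(C)C)[C@H]1[C@H](O[Si](C)(C)C(C)(C)C)C(=O)C(C)CCC[C@@](C)(O)[C@@H](OC(=O)CC(C)C)[C@@H]1O[Si](CC)(CC)CC | intermediate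
22 | hydroxy ester: 21 with free C1–OH and free CH2OH | COC(=O)C(CO)[C@H]1[C@H](O[Si](C)(C)C(C)(C)C)C(=O)C(C)CCC[C@@](C)(O)[C@@H](OC(=O)CC(C)C)[C@@H]1O | intermediate
23 | trans-fused γ-lactone with CH2OH at C11, C3–OTBS, C10 isovalerate | OCC1C(=O)O[C@@H]2[C@@H]1[C@H](O[Si](C)(C)C(C)(C)C)C(=O)C(C)CCC[C@@](C)(O)[C@H]2OC(=O)CC(C)C | intermediate
24 | primary mesylate of 23 | CS(=O)(=O)OCC1C(=O)O[C@@H]2[C@@H]1[C@H](O[Si](C)(C)C(C)(C)C)C(=O)C(C)CCC[C@@](C)(O)[C@H]2OC(=O)CC(C)C | intermediate
25 | C3-O-TBS ether of the target | C=C1C(=O)O[C@@H]2[C@@H]1[C@H](O[Si](C)(C)C(C)(C)C)C(=O)[C@@H](C)CCC[C@@](C)(O)[C@H]2OC(=O)CC(C)C | intermediate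
26 | CNP0240128.1 | C=C1C(=O)O[C@@H]2[C@@H]1[C@H](O)C(=O)[C@@H](C)CCC[C@@](C)(O)[C@H]2OC(=O)CC(C)C | target

Total step count: 15. Longest linear sequence: 14 steps (steps 1, 2 and 4–15); step 3 is a one-step side branch.

Steps least certain to work

**Step 4 (key step).** The most likely failure is low conversion combined with secondary photolysis of the product and some leakage into the head-to-head orientation. The fully substituted enol adds slowly, while 8 has a ketone next to a strained quaternary cyclobutane carbon and absorbs in the same region. Fallback: from 4, acetylation (Ac2O, pyridine) gives the enol acetate F1, a fixed enone chromophore with no tautomer equilibrium. Irradiation with 6 gives the stable cyclobutyl acetate F2, so no diketone is present during irradiation. K2CO3 in MeOH then frees the cyclobutanol, which fragments, and the route is rejoined at 8.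

**Step 5.** The most likely failure is transannular pinacol coupling of the two carbonyls, or aldol addition of the samarium enolate to C4, in place of fragmentation; an eight-membered 1,5-dione holds its carbonyls face to face. Cleavage of the exocyclic cyclobutane bond is a second possible leak. Fallback: from 8, LiBH(s-Bu)3 at −78 °C reduces the less hindered C4 carbonyl (C10 is flanked by the quaternary carbon) to the hydroxy ketone F3. The same SmI2 conditions now meet a single ketone and give the ring-expanded hydroxy ketone F4. Dess–Martin periodinane returns to 9.

**Step 8.** The most likely failure is incomplete discrimination between the two enol ethers, with over-oxidation, and partial ring closure of the C1 hydroxyl onto the ester before it is silylated. The disfavoured arm is only slowed, not blocked, and the C11 epimers perturb the two arms differently. Fallback: a Shi epoxidation of 13 (fructose-derived ketone of the matching hand, KHSO5, buffered MeCN–H2O, 0 °C) puts the choice of arm and face under a different reagent geometry. It would give the silyloxy epoxide F5, which is hydrolysed in pH 4 buffer to 14 and silylated as before, rejoining at 15.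

**Step 9.** The most likely failure is poor facial selectivity in the oxidation of the tetrasubstituted enolate. A 1,3-relationship across a carbonyl is a weak control element in a flexible ring, and the silyl ether on C1 sits on the face that has to be attacked. Fallback: reagent control replaces substrate control. From 15, the same enolate is oxidised with the enantiomer of (camphorsulfonyl)oxaziridine that matches the required face, a reagent class that performs best on exactly such fully substituted enolates. The route is rejoined at 16 with no new compound (F0).

**Step 14.** The most likely failure is that equilibration at C5 settles at an unfavourable ratio or begins to epimerise C3, since nothing guarantees that the required epimer is the more stable one in the silylated compound. Fallback: kinetic protonation replaces thermodynamic control. From 25 (either epimer or the mixture), TMSOTf and Et3N give the C4=C5 silyl enol ether F6, in which the C9 hydroxyl is silylated too. HF·pyridine at −40 °C then protonates C5 from the peripheral face and removes all silyl groups, arriving directly at 26.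

Further compounds

F1 | step 4 | methyl 2-(3-acetoxy-4-methyl-5-oxocyclohex-3-en-1-yl)acetate | COC(=O)CC1CC(OC(C)=O)=C(C)C(=O)C1
F2 | step 4 | O-acetyl derivative of photoadduct 7 (racemic) | COC(=O)CC1CC(=O)[C@]2(C)[C@H]3CC[C@@]3(C)[C@]2(OC(C)=O)C1
F3 | step 5 | C4 carbinol of 8 (racemic) | COC(=O)CC1CC(O)C(C)[C@@H]2CC[C@]2(C)C(=O)C1
F4 | step 5 | methyl 2-(4-hydroxy-5,9-dimethyl-10-oxocyclodec-2-yl)acetate (target ring locants) | COC(=O)CC1CC(O)C(C)CCCC(C)C(=O)C1
F5 | step 8 | C10,C1-silyloxy epoxide of 13 (oxygen trans to the C2 branch) | COC(=O)C(CO[Si](C)(C)C(C)(C)C)[C@H]1/C=C(O[Si](C)(C)C(C)(C)C)\C(C)CCCC(C)[C@]2(O[Si](C)(C)C(C)(C)C)O[C@H]12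
F0 | step 9 | none | none
F6 | step 14 | C4=C5 trimethylsilyl enol ether of 25 with C9–O-trimethylsilyl | C=C1C(=O)O[C@@H]2[C@@H]1[C@H](O[Si](C)(C)C(C)(C)C)/C(O[Si](C)(C)C)=C(C)\CCC[C@@](C)(O[Si](C)(C)C)[C@H]2OC(=O)CC(C)C
A1 | alternative 1 | ten-membered C7 phenyl sulfone with free C9 tertiary alcohol, C4 dioxolane, C3–OPMB, C1–OTBS, C10–OTES | CC(C)(C)[Si](C)(C)O[C@@H]1[C@@H](C(=C)CO[Si](C)(C)C(C)(C)C)[C@H](OCc2ccc(OC)cc2)C3(OCCO3)[C@@H](C)C[C@@H](S(=O)(=O)c4ccccc4)C[C@@](C)(O)[C@H]1O[Si](CC)(CC)CC
A2 | alternative 2 | ten-membered trans-fused lactone with free C10 hydroxyl, C4 dithiane, C3–OTBS, C9–OMOM | C1C(=O)O[C@@H]2[C@@H]1[C@H](O[Si](C)(C)C(C)(C)C)C3(SCCCS3)[C@@H](C)CCC[C@@](C)(OCOC)[C@H]2O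
A3 | alternative 3 | C4 dithioketal of the target | C=C1C(=O)O[C@@H]2[C@@H]1[C@H](O)C3(SCCCS3)[C@@H](C)CCC[C@@](C)(O)[C@H]2OC(=O)CC(C)C
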